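**Plan**

1. Retrosynthesis: the acetate and the silyl ether go last; ring B (the cyclopentenone) is cut at its C=C by ring-closing metathesis and at the bond between its two stereocentres by an Ireland–Claisen rearrangement of a (2S,3E)-pent-3-en-2-yl ester.
2. Ring A is numbered as in the target name (C1 carbinol carbon with OH and CH2OAc, C2 bearing ring B, C3 bearing the dienyl chain). Its stereocentres are removed one by one: H at C2 (conjugate hydride), OH at C1 ([2,3] selenoxide shift), dienyl chain at C3 (alkenylcuprate, inversion).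
3. What remains is a flat 2,3-disubstituted cyclopent-2-enone with C3 as carbonyl and a tetrasubstituted C1=C2 alkene; this bond is cut by retro-aldol condensation to a 1,4-diketone, itself a Stetter union of two four-carbon pieces.
4. Enabling feature: C3 of ring A can stand at the ketone level, so C2 becomes an enolisable α-CH2 and C1 (an α-silyloxy ketone carbon) the electrophile across the C4–C5 ethylene bridge; ring A therefore closes as a jasmonoid-type enone.
5. Forward order: dienyl iodide (steps 1–3); ring A by Stetter reaction and aldol condensation (4–7); stereocentres C3, C1, C2 in that order (9–13), which ends in the all-cis array; ring B (14–17); desilylation and acetylation (18–19).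
6. Stereochemistry: (R)-CBS catalyst (C3, then inverted), substrate control from C3 (C1 and C2), chair chirality transfer from (2S,3E)-pent-3-en-2-ol (both ring-B centres), trans-hydroalumination of but-2-yn-1-ol (Z alkene).

Key step: step 7

Remark: 7 and 8 are used as racemates because their stereocentre is removed in step 5; (2S,3E)-pent-3-en-2-ol (14) is taken as a catalogue compound.

**Route**

Step 1
Reactants: 1 but-2-yn-1-ol
Product: 3 (2Z)-3-iodobut-2-en-1-ol, via alkenylaluminate 2 (not isolated)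
Conditions: NaAlH2(OCH2CH2OMe)2, THF, 0 °C to rt; then I2, −78 °C
Reagents that add atoms: iodine, II
Why: hydroxyl-directed trans-hydroalumination of the propargylic alcohol places aluminium on C3 cis to the CH2O group (five-membered alkoxyaluminate), and iodinolysis with retention should give the Z vinyl iodide that fixes the side-chain alkene geometry.

Step 2
Reactants: 3 (2Z)-3-iodobut-2-en-1-ol
Product: 4 (2Z)-1-bromo-3-iodobut-2-ene
Conditions: CBr4, PPh3, CH2Cl2, 0 °C
Reagents that add atoms: carbon tetrabromide, BrC(Br)(Br)Br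
Why: Appel bromination of the primary allylic alcohol, which leaves the vinyl iodide and the alkene geometry untouched.

Step 3
Reactants: 4 (2Z)-1-bromo-3-iodobut-2-ene; 5 (2-methylprop-1-en-1-yl)magnesium bromide
Product: 6 (2Z)-2-iodo-6-methylhepta-2,5-diene
Conditions: Li2CuCl4 (3 mol%), THF, −30 to 0 °C
Reagents that add atoms: none
Why: copper-catalysed SN2 allylation of an alkenyl Grignard reagent by a primary allylic bromide; the fully substituted γ-carbon disfavours SN2' and the vinyl iodide should be inert at this temperature.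

Step 4
Reactants: 7 but-3-ene-1,2-diol
Product: 8 1-{[tri(propan-2-yl)silyl]oxy}but-3-en-2-ol
Conditions: TIPSCl, imidazole, CH2Cl2, 0 °C
Reagents that add atoms: chlorotri(propan-2-yl)silane, CC(C)[Si](Cl)(C(C)C)C(C)C
Why: the bulky silyl chloride should silylate the primary hydroxyl selectively; the base-stable TIPS ether is chosen to survive step 7.

Step 5
Reactants: 8 1-{[tri(propan-2-yl)silyl]oxy}but-3-en-2-ol
Product: 9 1-{[tri(propan-2-yl)silyl]oxy}but-3-en-2-one
Conditions: Dess–Martin periodinane, CH2Cl2, 0 °C to rt; used at once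
Reagents that add atoms: none
Why: non-basic oxidation of the secondary allylic alcohol to the vinyl ketone needed as Michael acceptor.

Step 6
Reactants: 9 1-{[tri(propan-2-yl)silyl]oxy}but-3-en-2-one; 10 methyl 4-oxobutanoate
Product: 11 methyl 4,7-dioxo-8-{[tri(propan-2-yl)silyl]oxy}octanoate
Conditions: 3-benzyl-5-(2-hydroxyethyl)-4-methylthiazolium chloride (10 mol%), Et3N (30 mol%), EtOH, 70 °C
Reagents that add atoms: none
Why: Stetter reaction, in which the Breslow intermediate of the aliphatic aldehyde adds 1,4 to the vinyl ketone and gives the 1,4-diketone.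

Step 7
Reactants: 11 methyl 4,7-dioxo-8-{[tri(propan-2-yl)silyl]oxy}octanoate
Product: 13 2-[5-oxo-2-({[tri(propan-2-yl)silyl]oxy}methyl)cyclopent-1-en-1-yl]acetic acid, via aldol adduct 12 (not isolated)
Conditions: KOH (3 equiv), MeOH/H2O, 50 °C; then 1 M HCl to pH 3
Reagents that add atoms: potassium hydroxide, [K+].[OH-]
Why: hydroxide saponifies the ester, then the enolate of the CH2 between the C4 ketone and the carboxylate arm adds to the α-silyloxy C7 ketone (5-enolexo-exo-trig aldol) and the aldolate loses water by E1cB, which closes ring A and forms the bond between its later carbinol carbon C1 and C2 as a tetrasubstituted C=C. The closest known reaction type is the base-mediated cyclodehydration of 2,5-diketones to 2,3-disubstituted cyclopent-2-enones used for jasmonoids. The step deliberately creates no stereocentre: it delivers a planar ring on which each ring-A stereocentre is then written by a separate face-selective event. The selectivity needed is regiochemical, namely which enolate attacks which ketone. It should be secured because the α-silyloxy ketone is the better electrophile, its own α-CH2 is shielded by the TIPS group, the other closures would give three-membered rings, and only this mode ends, after irreversible dehydration, in the favoured tetrasubstituted enone. Aqueous hydroxide is used so that the carboxylate, not an ester, is present and a Dieckmann-type closure is excluded.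

Step 8
Reactants: 13 2-[5-oxo-2-({[tri(propan-2-yl)silyl]oxy}methyl)cyclopent-1-en-1-yl]acetic acid; 14 (2S,3E)-pent-3-en-2-ol
Product: 15 (2S,3E)-pent-3-en-2-yl 2-[5-oxo-2-({[tri(propan-2-yl)silyl]oxy}methyl)cyclopent-1-en-1-yl]acetate
Conditions: EDC·HCl, DMAP (10 mol%), CH2Cl2, 0 °C to rt
Reagents that add atoms: none
Why: Steglich-type esterification installs the chiral allylic ester needed for step 14 while the molecule still has no base-sensitive stereocentre.

Step 9
Reactants: 15 (2S,3E)-pent-3-en-2-yl 2-[5-oxo-2-({[tri(propan-2-yl)silyl]oxy}methyl)cyclopent-1-en-1-yl]acetate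
Product: 16 (2S,3E)-pent-3-en-2-yl 2-[(5S)-5-hydroxy-2-({[tri(propan-2-yl)silyl]oxy}methyl)cyclopent-1-en-1-yl]acetate
Conditions: (R)-2-methyl-CBS-oxazaborolidine (15 mol%), catecholborane, toluene, −78 °C
Reagents that add atoms: none
Why: CBS reduction of an α,β-disubstituted cyclopentenone, in which the tetrasubstituted alkene side acts as the large group, so the (R)-catalyst should give the (S)-allylic alcohol; the ester and the propenyl group are untouched by catecholborane at this temperature.

Step 10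
Reactants: 16 (2S,3E)-pent-3-en-2-yl 2-[(5S)-5-hydroxy-2-({[tri(propan-2-yl)silyl]oxy}methyl)cyclopent-1-en-1-yl]acetate
Product: 17 (2S,3E)-pent-3-en-2-yl 2-[(5S)-5-[(diethoxyphosphoryl)oxy]-2-({[tri(propan-2-yl)silyl]oxy}methyl)cyclopent-1-en-1-yl]acetate
Conditions: ClP(O)(OEt)2, pyridine, DMAP (cat.), CH2Cl2, −20 °C; used crude without delay
Reagents that add atoms: diethyl chlorophosphate, CCOP(=O)(Cl)OCC
Why: O-phosphorylation activates the allylic alcohol with retention at carbon.

Step 11
Reactants: 17 (2S,3E)-pent-3-en-2-yl 2-[(5S)-5-[(diethoxyphosphoryl)oxy]-2-({[tri(propan-2-yl)silyl]oxy}methyl)cyclopent-1-en-1-yl]acetate; 6 (2Z)-2-iodo-6-methylhepta-2,5-diene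
Product: 20 (2S,3E)-pent-3-en-2-yl 2-[(5S)-5-[(2Z)-6-methylhepta-2,5-dien-2-yl]-2-({[tri(propan-2-yl)silyl]oxy}methyl)cyclopent-1-en-1-yl]acetate, via alkenyllithium 18 (not isolated), via dialkenylcuprate 19 (not isolated)
Conditions: 6 (2.2 equiv), t-BuLi (4.4 equiv), Et2O, −78 °C; CuI (1.1 equiv), −40 °C; then 17, −78 to −20 °C
Reagents that add atoms: none
Why: stereospecific allylic substitution by a lithium dialkenylcuprate: monovalent copper adds anti to the phosphate, and the allyl intermediate of trivalent copper eliminates reductively at the secondary terminus because the other terminus is fully substituted. Net inversion should place the dienyl chain at ring-A C3 with the configuration of the target (S in this compound), and iodine–lithium exchange and transmetalation keep the Z alkene geometry.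

Step 12
Reactants: 20 (2S,3E)-pent-3-en-2-yl 2-[(5S)-5-[(2Z)-6-methylhepta-2,5-dien-2-yl]-2-({[tri(propan-2-yl)silyl]oxy}methyl)cyclopent-1-en-1-yl]acetate
Product: 24 (2S,3E)-pent-3-en-2-yl (2E)-2-[(2R,5S)-2-hydroxy-5-[(2Z)-6-methylhepta-2,5-dien-2-yl]-2-({[tri(propan-2-yl)silyl]oxy}methyl)cyclopentylidene]acetate, via α-selenide 21 (not isolated), via selenoxide 22 (not isolated), via selenenate 23 (not isolated)
Conditions: LiN(i-Pr)2 (1.1 equiv), THF, −78 °C; PhSeBr, −78 °C; then 30% H2O2, pyridine, CH2Cl2, 0 °C to rt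
Reagents that add atoms: hydrogen peroxide, OO
Why: α-selenenylation of the deconjugated ester enolate, oxidation, and [2,3]-sigmatropic shift of the allylic selenoxide (Mislow–Evans type) transfer oxygen to the tetrasubstituted ring-A C1 on the face opposite the C3 side chain, which sets the tertiary carbinol. The alkene moves into conjugation as the E enoate (ester arm on the C3 side, to avoid allylic strain with the CH2OTIPS group), which cannot lactonise.

Step 13
Reactants: 24 (2S,3E)-pent-3-en-2-yl (2E)-2-[(2R,5S)-2-hydroxy-5-[(2Z)-6-methylhepta-2,5-dien-2-yl]-2-({[tri(propan-2-yl)silyl]oxy}methyl)cyclopentylidene]acetate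
Product: 25 (2S,3E)-pent-3-en-2-yl 2-[(1R,2R,5R)-2-hydroxy-5-[(2Z)-6-methylhepta-2,5-dien-2-yl]-2-({[tri(propan-2-yl)silyl]oxy}methyl)cyclopentyl]acetate
Conditions: [(Ph3P)CuH]6 (0.4 equiv), benzene, H2O (3 equiv), rt
Reagents that add atoms: none
Why: conjugate hydride addition (Stryker reagent) to the exocyclic enoate. The hydride should reach ring-A C2 from the face that carries only the tertiary OH and the C3–H, opposite the CH2OTIPS and dienyl groups, so the acetate arm ends cis to both neighbours and the all-cis ring A results.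

Step 14
Reactants: 25 (2S,3E)-pent-3-en-2-yl 2-[(1R,2R,5R)-2-hydroxy-5-[(2Z)-6-methylhepta-2,5-dien-2-yl]-2-({[tri(propan-2-yl)silyl]oxy}methyl)cyclopentyl]acetate
Product: 28 (2S,3R,4E)-2-[(1S,2R,5R)-2-hydroxy-5-[(2Z)-6-methylhepta-2,5-dien-2-yl]-2-({[tri(propan-2-yl)silyl]oxy}methyl)cyclopentyl]-3-methylhex-4-enoic acid, via silyl ketene acetal 26 (not isolated), via silyl ester 27 (not isolated)
Conditions: LiN(i-Pr)2 (2.3 equiv), THF, −78 °C; TMSCl (3 equiv); −78 °C to rt; then 1 M HCl
Reagents that add atoms: none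
Why: Ireland–Claisen rearrangement: kinetic enolisation in THF gives the ketene acetal with the ring substituent cis to the allyloxy oxygen, and a chair transition state with the carbinol methyl equatorial transfers the S configuration of the pentenyl ester to both new centres (2S,3R, anti), the arrangement that becomes cis on ring B. The tertiary OH is silylated in the flask and freed on work-up.

Step 15
Reactants: 28 (2S,3R,4E)-2-[(1S,2R,5R)-2-hydroxy-5-[(2Z)-6-methylhepta-2,5-dien-2-yl]-2-({[tri(propan-2-yl)silyl]oxy}methyl)cyclopentyl]-3-methylhex-4-enoic acid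
Product: 29 (2S,3R,4E)-2-[(1S,2R,5R)-2-hydroxy-5-[(2Z)-6-methylhepta-2,5-dien-2-yl]-2-({[tri(propan-2-yl)silyl]oxy}methyl)cyclopentyl]-N-methoxy-N,3-dimethylhex-4-enamide
Conditions: MeNHOMe·HCl, EDC·HCl, HOBt, i-Pr2NEt, CH2Cl2, 0 °C to rt
Reagents that add atoms: N,O-dimethylhydroxylamine hydrochloride, CNOC.Cl
Why: carbodiimide coupling to the Weinreb amide under conditions that should not enolise the α-stereocentre; the trans tertiary OH cannot lactonise and does not acylate.

Step 16
Reactants: 29 (2S,3R,4E)-2-[(1S,2R,5R)-2-hydroxy-5-[(2Z)-6-methylhepta-2,5-dien-2-yl]-2-({[tri(propan-2-yl)silyl]oxy}methyl)cyclopentyl]-N-methoxy-N,3-dimethylhex-4-enamide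
Product: 30 (4S,5R,6E)-4-[(1S,2R,5R)-2-hydroxy-5-[(2Z)-6-methylhepta-2,5-dien-2-yl]-2-({[tri(propan-2-yl)silyl]oxy}methyl)cyclopentyl]-5-methylocta-1,6-dien-3-one
Conditions: vinylmagnesium bromide (4 equiv), THF, −78 to 0 °C; inverse quench into cold 1 M HCl
Reagents that add atoms: vinylmagnesium bromide, C=C[Mg]Br
Why: Weinreb ketone synthesis, in which the chelated tetrahedral intermediate prevents over-addition; one equivalent of the Grignard reagent is consumed by the tertiary OH, and the acidic inverse quench keeps the liberated amine from adding to the vinyl ketone.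

Step 17
Reactants: 30 (4S,5R,6E)-4-[(1S,2R,5R)-2-hydroxy-5-[(2Z)-6-methylhepta-2,5-dien-2-yl]-2-({[tri(propan-2-yl)silyl]oxy}methyl)cyclopentyl]-5-methylocta-1,6-dien-3-one
Product: 31 (4R,5S)-5-[(1S,2R,5R)-2-hydroxy-5-[(2Z)-6-methylhepta-2,5-dien-2-yl]-2-({[tri(propan-2-yl)silyl]oxy}methyl)cyclopentyl]-4-methylcyclopent-2-en-1-one
Conditions: second-generation Hoveyda–Grubbs catalyst (5 mol%), CH2Cl2, 40 °C
Reagents that add atoms: none
Why: ring-closing metathesis between the vinyl ketone and the propenyl group closes ring B with loss of propene; the trisubstituted side-chain alkenes should be too hindered to compete, and the neutral conditions preserve the epimerisable cis centre next to the ketone.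

Step 18
Reactants: 31 (4R,5S)-5-[(1S,2R,5R)-2-hydroxy-5-[(2Z)-6-methylhepta-2,5-dien-2-yl]-2-({[tri(propan-2-yl)silyl]oxy}methyl)cyclopentyl]-4-methylcyclopent-2-en-1-one
Product: 32 (4R,5S)-5-[(1S,2R,5R)-2-hydroxy-2-(hydroxymethyl)-5-[(2Z)-6-methylhepta-2,5-dien-2-yl]cyclopentyl]-4-methylcyclopent-2-en-1-one
Conditions: HF·pyridine, pyridine, THF, 0 °C to rt
Reagents that add atoms: none
Why: fluoride cleavage of the primary TIPS ether under buffered, non-basic conditions that should not epimerise the centre next to the ketone.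

Step 19
Reactants: 32 (4R,5S)-5-[(1S,2R,5R)-2-hydroxy-2-(hydroxymethyl)-5-[(2Z)-6-methylhepta-2,5-dien-2-yl]cyclopentyl]-4-methylcyclopent-2-en-1-one
Product: 33 [(1R,2S,3R)-1-hydroxy-3-[(2Z)-6-methylhepta-2,5-dien-2-yl]-2-[(1S,5R)-5-methyl-2-oxocyclopent-3-en-1-yl]cyclopentyl]methyl acetate
Conditions: Ac2O (1.2 equiv), pyridine, CH2Cl2, 0 °C
Reagents that add atoms: acetic anhydride, CC(=O)OC(C)=O
Why: the primary hydroxyl should be acetylated selectively; the tertiary hydroxyl does not react without an acylation catalyst.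

**Compound list**

1 | but-2-yn-1-ol | CC#CCO | starting material
2 | sodium alkenylaluminate from trans-hydroalumination of 1 | CC1=CCO[Al-]1(OCCOC)OCCOC.[Na+] | intermediate (not isolated)
3 | (2Z)-3-iodobut-2-en-1-ol | C/C(I)=C/CO | intermediate
4 | (2Z)-1-bromo-3-iodobut-2-ene | C/C(I)=C/CBr | intermediate
5 | (2-methylprop-1-en-1-yl)magnesium bromide | CC(C)=C[Mg]Br | starting material
6 | (2Z)-2-iodo-6-methylhepta-2,5-diene | C/C(I)=C/CC=C(C)C | intermediate
7 | but-3-ene-1,2-diol (racemate) | C=CC(O)CO | starting material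
8 | 1-{[tri(propan-2-yl)silyl]oxy}but-3-en-2-ol (racemate) | C=CC(O)CO[Si](C(C)C)(C(C)C)C(C)C | intermediate
9 | 1-{[tri(propan-2-yl)silyl]oxy}but-3-en-2-one | C=CC(=O)CO[Si](C(C)C)(C(C)C)C(C)C | intermediate
10 | methyl 4-oxobutanoate | COC(=O)CCC=O | starting material
11 | methyl 4,7-dioxo-8-{[tri(propan-2-yl)silyl]oxy}octanoate | COC(=O)CCC(=O)CCC(=O)CO[Si](C(C)C)(C(C)C)C(C)C | intermediate
12 | potassium 2-[2-hydroxy-5-oxo-2-({[tri(propan-2-yl)silyl]oxy}methyl)cyclopentyl]acetate (aldol adduct, stereoisomer mixture) | [K+].[O-]C(=O)CC1C(=O)CCC1(O)CO[Si](C(C)C)(C(C)C)C(C)C | intermediate (not isolated)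
13 | 2-[5-oxo-2-({[tri(propan-2-yl)silyl]oxy}methyl)cyclopent-1-en-1-yl]acetic acid | OC(=O)CC1=C(CO[Si](C(C)C)(C(C)C)C(C)C)CCC1=O | intermediate
14 | (2S,3E)-pent-3-en-2-ol | C/C=C/[C@H](C)O | starting material
15 | (2S,3E)-pent-3-en-2-yl 2-[5-oxo-2-({[tri(propan-2-yl)silyl]oxy}methyl)cyclopent-1-en-1-yl]acetate | CC(C)[Si](OCC1=C(CC(=O)O[C@@H](C)/C=C/C)C(=O)CC1)(C(C)C)C(C)C | intermediate
16 | (2S,3E)-pent-3-en-2-yl 2-[(5S)-5-hydroxy-2-({[tri(propan-2-yl)silyl]oxy}methyl)cyclopent-1-en-1-yl]acetate | CC(C)[Si](OCC1=C(CC(=O)O[C@@H](C)/C=C/C)[C@@H](O)CC1)(C(C)C)C(C)C | intermediate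
17 | (2S,3E)-pent-3-en-2-yl 2-[(5S)-5-[(diethoxyphosphoryl)oxy]-2-({[tri(propan-2-yl)silyl]oxy}methyl)cyclopent-1-en-1-yl]acetate | CC(C)[Si](OCC1=C(CC(=O)O[C@@H](C)/C=C/C)[C@@H](OP(=O)(OCC)OCC)CC1)(C(C)C)C(C)C | intermediate
18 | [(2E)-6-methylhepta-2,5-dien-2-yl]lithium | [Li]/C(C)=C\CC=C(C)C | intermediate (not isolated)
19 | lithium bis[(2Z)-6-methylhepta-2,5-dien-2-yl]cuprate | [Li+].CC(C)=CC/C=C(C)\[Cu-]/C(C)=C\CC=C(C)C | intermediate (not isolated)
20 | (2S,3E)-pent-3-en-2-yl 2-[(5S)-5-[(2Z)-6-methylhepta-2,5-dien-2-yl]-2-({[tri(propan-2-yl)silyl]oxy}methyl)cyclopent-1-en-1-yl]acetate | CC(C)[Si](OCC1=C(CC(=O)O[C@@H](C)/C=C/C)[C@H](/C(C)=C\CC=C(C)C)CC1)(C(C)C)C(C)C | intermediate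
21 | α-(phenylselanyl) derivative of 20 (both epimers at the selenium-bearing carbon) | CC(C)[Si](OCC1=C(C([Se]c2ccccc2)C(=O)O[C@@H](C)/C=C/C)[C@H](/C(C)=C\CC=C(C)C)CC1)(C(C)C)C(C)C | intermediate (not isolated)
22 | selenoxide of 21 | CC(C)[Si](OCC1=C(C([Se](=O)c2ccccc2)C(=O)O[C@@H](C)/C=C/C)[C@H](/C(C)=C\CC=C(C)C)CC1)(C(C)C)C(C)C | intermediate (not isolated)
23 | O-(phenylselanyl) ether (selenenate) of 24 | CC(C)[Si](OC[C@@]1(O[Se]c2ccccc2)CC[C@@H](/C(C)=C\CC=C(C)C)/C1=C\C(=O)O[C@@H](C)/C=C/C)(C(C)C)C(C)C | intermediate (not isolated)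
24 | (2S,3E)-pent-3-en-2-yl (2E)-2-[(2R,5S)-2-hydroxy-5-[(2Z)-6-methylhepta-2,5-dien-2-yl]-2-({[tri(propan-2-yl)silyl]oxy}methyl)cyclopentylidene]acetate | CC(C)[Si](OC[C@@]1(O)CC[C@@H](/C(C)=C\CC=C(C)C)/C1=C\C(=O)O[C@@H](C)/C=C/C)(C(C)C)C(C)C | intermediate
25 | (2S,3E)-pent-3-en-2-yl 2-[(1R,2R,5R)-2-hydroxy-5-[(2Z)-6-methylhepta-2,5-dien-2-yl]-2-({[tri(propan-2-yl)silyl]oxy}methyl)cyclopentyl]acetate | CC(C)[Si](OC[C@@]1(O)CC[C@@H](/C(C)=C\CC=C(C)C)[C@H]1CC(=O)O[C@@H](C)/C=C/C)(C(C)C)C(C)C | intermediate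
26 | bis(trimethylsilyl) ketene acetal of 25 (ring substituent cis to the allyloxy oxygen) | CC(C)[Si](OC[C@@]1(O[Si](C)(C)C)CC[C@@H](/C(C)=C\CC=C(C)C)[C@H]1/C=C(/O[Si](C)(C)C)O[C@@H](C)/C=C/C)(C(C)C)C(C)C | intermediate (not isolated)
27 | trimethylsilyl ester of O-trimethylsilylated 28 | CC(C)[Si](OC[C@@]1(O[Si](C)(C)C)CC[C@@H](/C(C)=C\CC=C(C)C)[C@H]1[C@@H](C(=O)O[Si](C)(C)C)[C@H](C)/C=C/C)(C(C)C)C(C)C | intermediate (not isolated)
28 | (2S,3R,4E)-2-[(1S,2R,5R)-2-hydroxy-5-[(2Z)-6-methylhepta-2,5-dien-2-yl]-2-({[tri(propan-2-yl)silyl]oxy}methyl)cyclopentyl]-3-methylhex-4-enoic acid | CC(C)[Si](OC[C@@]1(O)CC[C@@H](/C(C)=C\CC=C(C)C)[C@H]1[C@@H](C(=O)O)[C@H](C)/C=C/C)(C(C)C)C(C)C | intermediate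
29 | (2S,3R,4E)-2-[(1S,2R,5R)-2-hydroxy-5-[(2Z)-6-methylhepta-2,5-dien-2-yl]-2-({[tri(propan-2-yl)silyl]oxy}methyl)cyclopentyl]-N-methoxy-N,3-dimethylhex-4-enamide | CC(C)[Si](OC[C@@]1(O)CC[C@@H](/C(C)=C\CC=C(C)C)[C@H]1[C@@H](C(=O)N(C)OC)[C@H](C)/C=C/C)(C(C)C)C(C)C | intermediate
30 | (4S,5R,6E)-4-[(1S,2R,5R)-2-hydroxy-5-[(2Z)-6-methylhepta-2,5-dien-2-yl]-2-({[tri(propan-2-yl)silyl]oxy}methyl)cyclopentyl]-5-methylocta-1,6-dien-3-one | CC(C)[Si](OC[C@@]1(O)CC[C@@H](/C(C)=C\CC=C(C)C)[C@H]1[C@@H](C(=O)C=C)[C@H](C)/C=C/C)(C(C)C)C(C)C | intermediate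
31 | (4R,5S)-5-[(1S,2R,5R)-2-hydroxy-5-[(2Z)-6-methylhepta-2,5-dien-2-yl]-2-({[tri(propan-2-yl)silyl]oxy}methyl)cyclopentyl]-4-methylcyclopent-2-en-1-one | CC(C)[Si](OC[C@@]1(O)CC[C@@H](/C(C)=C\CC=C(C)C)[C@H]1[C@H]1C(=O)C=C[C@H]1C)(C(C)C)C(C)C | intermediate
32 | (4R,5S)-5-[(1S,2R,5R)-2-hydroxy-2-(hydroxymethyl)-5-[(2Z)-6-methylhepta-2,5-dien-2-yl]cyclopentyl]-4-methylcyclopent-2-en-1-one | OC[C@@]1(O)CC[C@@H](/C(C)=C\CC=C(C)C)[C@H]1[C@H]1C(=O)C=C[C@H]1C | intermediate
33 | [(1R,2S,3R)-1-hydroxy-3-[(2Z)-6-methylhepta-2,5-dien-2-yl]-2-[(1S,5R)-5-methyl-2-oxocyclopent-3-en-1-yl]cyclopentyl]methyl acetate | CC(=O)OC[C@@]1(O)CC[C@@H](/C(C)=C\CC=C(C)C)[C@H]1[C@H]1C(=O)C=C[C@H]1C | target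

**Summary**

Total step count: 19. Longest linear sequence: 16 steps (steps 4–19, from but-3-ene-1,2-diol); the iodide branch (steps 1–3) joins at step 11.

**Steps most likely to fail**

Step 11. The alkenyl group may be transferred to the fully substituted allyl terminus, the allylic phosphate may ionise before it reacts (erosion of configuration at C3), or the hindered alkenyl group may leave copper too slowly. The fallback sets out from 16, which would be converted with methyl chloroformate and pyridine into the allylic methyl carbonate F1. Iodide 6 would be converted (t-BuLi, then Bu3SnCl) into tributyl[(2Z)-6-methylhepta-2,5-dien-2-yl]stannane F2. A Stille allyl–alkenyl coupling (Pd2(dba)3, AsPh3, LiCl, THF/NMP, rt) would follow: zerovalent palladium ionises the carbonate with inversion, the alkenyl group passes from tin to palladium and is delivered from the metal face to the less hindered allyl terminus, so net inversion results as in the copper route. The fallback comes back to the route at 20.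

Step 12. Oxygen may be delivered to the wrong ring face, selenenylation may occur at the γ-carbon of the dienolate, or side-chain alkenes may be oxidised by peroxyseleninic acid. The fallback sets out from 20. Its lithium enolate would be hydroxylated at the α-carbon with 3-phenyl-2-(phenylsulfonyl)oxaziridine to give the α-hydroxy-β,γ-unsaturated ester F3. Ph3SiOReO3 (catalytic, Et2O, −50 to 0 °C) would then move the hydroxyl suprafacially to the ring carbon through a six-membered perrhenate ester, driven by conjugation of the new enoate. The reaction would be stopped early so that delivery to the less hindered face is not lost by equilibration. The fallback comes back at 24.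

Step 13. Hydride transfer may be too slow at the hindered β,β-disubstituted enoate, or the allylic ester may be cleaved reductively. The fallback sets out from 24 and replaces hydride transfer by electron transfer (SmI2, THF, H2O, Et3N, 0 °C). The β-carbon of the doubly reduced enoate would be protonated from the same open face, and the fallback comes back at 25. It makes no compound outside the list (F0).

Further compounds
F1 | step 11 | (2S,3E)-pent-3-en-2-yl 2-[(5S)-5-[(methoxycarbonyl)oxy]-2-({[tri(propan-2-yl)silyl]oxy}methyl)cyclopent-1-en-1-yl]acetate | CC(C)[Si](OCC1=C(CC(=O)O[C@@H](C)/C=C/C)[C@@H](OC(=O)OC)CC1)(C(C)C)C(C)C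
F2 | step 11 | tributyl[(2Z)-6-methylhepta-2,5-dien-2-yl]stannane | CCCC[Sn](CCCC)(CCCC)/C(C)=C\CC=C(C)C
F3 | step 12 | (2S,3E)-pent-3-en-2-yl 2-hydroxy-2-[(5S)-5-[(2Z)-6-methylhepta-2,5-dien-2-yl]-2-({[tri(propan-2-yl)silyl]oxy}methyl)cyclopent-1-en-1-yl]acetate (both epimers at the new carbinol) | CC(C)[Si](OCC1=C(C(O)C(=O)O[C@@H](C)/C=C/C)[C@H](/C(C)=C\CC=C(C)C)CC1)(C(C)C)C(C)C
F0 | step 13 | none | none
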